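**Retrosynthetic overview**
- Ring A (the oxolane O1–C2–C3–C4–C5) is the only ring built and is closed last, at O1–C2: DDQ turns the 3,4-dimethoxybenzylic methylene C2 (ring B) into a cation that the C5 hydroxyl captures.
- The C5 carbinol comes from Felkin–Anh reduction of the aryl ketone of ring C (3,4,5-trimethoxyphenyl). The C4–C5 bond comes from a boronate homologation with lithiated 3,4,5-trimethoxybenzyl carbamate, followed by C–B oxidation.
- The strategy rests on C3 and C4 of ring A: two adjacent CH(CH3) carbons of the same local handedness (cis-dimethyl), lying between the benzylic carbons C2 and C5. Both are inserted in turn, as the same chiral α-lithioethyl ester, into the C–B bond of 3,4-dimethoxybenzyl pinacol boronate (C2–C3 first, then C3–C4).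
- The two building blocks come from 3,4-dimethoxybenzyl chloride with B2pin2 and from 2,4,6-triisopropylbenzoic acid.

Key step: step 3

Remark: locants refer to ring A of the target, (2S,3S,4R,5R)-2-(3,4-dimethoxyphenyl)-3,4-dimethyl-5-(3,4,5-trimethoxyphenyl)oxolane (2,3-trans, 3,4-cis, 4,5-trans); the lithiated primary benzylic carbamate of step 5 is assumed to be configurationally labile, so C5 is left uncontrolled there and is set in steps 6 and 7.

**Route**

Step 1
Reactants: 1 4-(chloromethyl)-1,2-dimethoxybenzene; 2 bis(pinacolato)diboron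
Product: 3 2-[(3,4-dimethoxyphenyl)methyl]-4,4,5,5-tetramethyl-1,3,2-dioxaborolane
Conditions: Pd(PPh3)4 (zerovalent palladium, 3 mol %), KOAc, 1,4-dioxane, 80 °C
Reagents that add atoms: none
Why: Miyaura borylation of a benzylic halide (oxidative addition of the C–Cl bond, acetate-assisted transmetallation with B2pin2, reductive elimination) should give the benzyl boronic ester; no stereocentre is formed.

Step 2
Reactants: 4 2,4,6-triisopropylbenzoic acid
Product: 5 ethyl 2,4,6-triisopropylbenzoate
Conditions: EtI, K2CO3, DMF, 50 °C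
Reagents that add atoms: iodoethane, CCI
Why: SN2 O-alkylation of the carboxylate avoids attack at the carbonyl carbon, which the two ortho isopropyl groups block towards Fischer esterification.

Step 3
Reactants: 3 2-[(3,4-dimethoxyphenyl)methyl]-4,4,5,5-tetramethyl-1,3,2-dioxaborolane; 5 ethyl 2,4,6-triisopropylbenzoate (one portion per cycle)
Product: 10 2-[(2R,3R)-4-(3,4-dimethoxyphenyl)-3-methylbutan-2-yl]-4,4,5,5-tetramethyl-1,3,2-dioxaborolane, via lithiated benzoate 6 (not isolated), via first boronate complex 7 (not isolated), via mono-homologated boronic ester 8 (not isolated), via second boronate complex 9 (not isolated)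
Conditions: cycle 1: 5 (1.4 equiv), (−)-sparteine (1.4 equiv), s-BuLi (1.3 equiv), Et2O, −78 °C, 5 h; add 3, −78 °C, 2 h; then 35 °C, 16 h; aq. HCl wash, short silica plug. Cycle 2: crude 8 added to a second batch of 6 made the same way, −78 °C, 3 h; then 35 °C, 16 h
Reagents that add atoms: none
Why: s-BuLi/(−)-sparteine removes the pro-S α-proton of 5 to give the configurationally stable (S)-carbenoid 6, which adds to boron of 3 with retention to give boronate 7; on warming, the benzyl group shifts from boron to carbon antiperiplanar to the departing triisopropylbenzoate, with inversion at the carbenoid carbon, which forms C2–C3 and the (R)-ester 8. The second cycle repeats this on 8 through boronate 9, the secondary alkyl group now migrating with retention at its own carbon, which forms C3–C4 and gives (2R,3R)-10. The closest known reaction type is exactly this lithiation–borylation (assembly-line) homologation of pinacol boronic esters with sparteine-ligated α-lithioethyl triisopropylbenzoate, a reagent-controlled 1,2-metallate rearrangement. No ring is closed in this step. Both new stereocentres (C3 and C4 of the target) are set by the reagent, that is by using (−)-sparteine in both cycles, and the stereospecific 1,2-shift passes this on whatever the configuration already present, so the like (cis-dimethyl) pair results. The step needs one insertion per cycle and carbon rather than oxygen migration: the first is secured because boronates 7 and 9 do not rearrange at −78 °C while surplus 6 is destroyed on warming before the shift begins, the second by the good migrating ability of the benzyl and secondary alkyl groups compared with the pinacol oxygen atoms.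

Step 4
Reactants: 11 (3,4,5-trimethoxyphenyl)methanol
Product: 12 (3,4,5-trimethoxyphenyl)methyl N,N-diisopropylcarbamate
Conditions: NaH, THF, 0 °C; then iPr2NCOCl, 0 → 60 °C
Reagents that add atoms: N,N-diisopropylcarbamoyl chloride, CC(C)N(C(C)C)C(Cl)=O
Why: O-carbamoylation of the sodium alkoxide (acyl substitution) should give the carbamate that directs benzylic lithiation and later acts as the leaving group.

Step 5
Reactants: 10 2-[(2R,3R)-4-(3,4-dimethoxyphenyl)-3-methylbutan-2-yl]-4,4,5,5-tetramethyl-1,3,2-dioxaborolane; 12 (3,4,5-trimethoxyphenyl)methyl N,N-diisopropylcarbamate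
Product: 16 (1RS,2R,3R)-4-(3,4-dimethoxyphenyl)-2,3-dimethyl-1-(3,4,5-trimethoxyphenyl)butan-1-ol (both C1 epimers), via lithiated carbamate 13 (not isolated), via third boronate complex 14 (not isolated), via benzylic boronic ester 15 (not isolated)
Conditions: 12 (1.3 equiv), TMEDA, s-BuLi, Et2O, −78 °C, 1 h; add 10, −78 °C, 2 h; → rt, 16 h; then NaOH, H2O2, THF/H2O, 0 °C → rt
Reagents that add atoms: hydrogen peroxide, OO
Why: benzylic α-lithiation of the carbamate, addition to boron and 1,2-shift of the secondary alkyl group with loss of carbamate (lithiation–borylation homologation) should form C4–C5 with retention at C4, and stereoretentive oxidation of the new C–B bond gives the carbinol; C5 is not controlled here and is corrected in steps 6 and 7.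

Step 6
Reactants: 16 (1RS,2R,3R)-4-(3,4-dimethoxyphenyl)-2,3-dimethyl-1-(3,4,5-trimethoxyphenyl)butan-1-ol
Product: 17 (2R,3R)-4-(3,4-dimethoxyphenyl)-2,3-dimethyl-1-(3,4,5-trimethoxyphenyl)butan-1-one
Conditions: Dess–Martin periodinane, CH2Cl2, 0 °C → rt
Reagents that add atoms: none
Why: Dess–Martin oxidation of the secondary benzylic alcohol should merge both C5 epimers into one ketone under non-basic conditions that leave the enolisable C4 centre untouched.

Step 7
Reactants: 17 (2R,3R)-4-(3,4-dimethoxyphenyl)-2,3-dimethyl-1-(3,4,5-trimethoxyphenyl)butan-1-one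
Product: 18 (1R,2R,3R)-4-(3,4-dimethoxyphenyl)-2,3-dimethyl-1-(3,4,5-trimethoxyphenyl)butan-1-ol
Conditions: LiBH(s-Bu)3 (L-Selectride), THF, −78 °C; aq. NH4Cl
Reagents that add atoms: none
Why: Felkin–Anh addition of the bulky hydride, with the C3-bearing chain on C4 antiperiplanar to the incoming hydride and the C4 hydrogen beside its trajectory, should give the 1,2-anti alcohol, that is R at C5 (4,5-trans after ring closure), set by the C4 centre.

Step 8
Reactants: 18 (1R,2R,3R)-4-(3,4-dimethoxyphenyl)-2,3-dimethyl-1-(3,4,5-trimethoxyphenyl)butan-1-ol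
Product: 19 (2S,3S,4R,5R)-2-(3,4-dimethoxyphenyl)-3,4-dimethyl-5-(3,4,5-trimethoxyphenyl)oxolane
Conditions: DDQ (1.1 equiv), 2,6-dichloropyridine, 4 Å MS, CH2Cl2, 0 °C → rt
Reagents that add atoms: none
Why: DDQ abstracts hydride from the C2 methylene, which is para to the 4-methoxy group of ring B, and the quinone-methide-like benzylic cation is captured by the C5 hydroxyl in a 5-exo closure of ring A (DDQ-mediated intramolecular benzylic oxidative etherification of electron-rich arylalkanols), the aryl group taking the position trans to the C3 methyl group so that C2 is set as S by the C3 centre.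

**Compound list**

1 | 4-(chloromethyl)-1,2-dimethoxybenzene | COc1ccc(CCl)cc1OC | starting material
2 | bis(pinacolato)diboron | CC1(C)OB(B2OC(C)(C)C(C)(C)O2)OC1(C)C | starting material
3 | 2-[(3,4-dimethoxyphenyl)methyl]-4,4,5,5-tetramethyl-1,3,2-dioxaborolane | COc1ccc(CB2OC(C)(C)C(C)(C)O2)cc1OC | intermediate
4 | 2,4,6-triisopropylbenzoic acid | CC(C)c1cc(C(C)C)c(C(=O)O)c(C(C)C)c1 | starting material
5 | ethyl 2,4,6-triisopropylbenzoate | CCOC(=O)c1c(C(C)C)cc(C(C)C)cc1C(C)C | intermediate
6 | (S)-1-lithioethyl 2,4,6-triisopropylbenzoate, as its (−)-sparteine complex | [Li][C@@H](C)OC(=O)c1c(C(C)C)cc(C(C)C)cc1C(C)C | intermediate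
7 | lithium 2-[(3,4-dimethoxyphenyl)methyl]-4,4,5,5-tetramethyl-2-[(1S)-1-(2,4,6-triisopropylbenzoyloxy)ethyl]-1,3,2-dioxaborolan-2-uide | COc1ccc(C[B-]2(OC(C)(C)C(C)(C)O2)[C@@H](C)OC(=O)c2c(C(C)C)cc(C(C)C)cc2C(C)C)cc1OC.[Li+] | intermediate
8 | 2-[(2R)-1-(3,4-dimethoxyphenyl)propan-2-yl]-4,4,5,5-tetramethyl-1,3,2-dioxaborolane | COc1ccc(C[C@@H](C)B2OC(C)(C)C(C)(C)O2)cc1OC | intermediate
9 | lithium 2-[(2R)-1-(3,4-dimethoxyphenyl)propan-2-yl]-4,4,5,5-tetramethyl-2-[(1S)-1-(2,4,6-triisopropylbenzoyloxy)ethyl]-1,3,2-dioxaborolan-2-uide | COc1ccc(C[C@@H](C)[B-]2(OC(C)(C)C(C)(C)O2)[C@@H](C)OC(=O)c2c(C(C)C)cc(C(C)C)cc2C(C)C)cc1OC.[Li+] | intermediate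
10 | 2-[(2R,3R)-4-(3,4-dimethoxyphenyl)-3-methylbutan-2-yl]-4,4,5,5-tetramethyl-1,3,2-dioxaborolane | COc1ccc(C[C@@H](C)[C@@H](C)B2OC(C)(C)C(C)(C)O2)cc1OC | intermediate
11 | (3,4,5-trimethoxyphenyl)methanol | COc1cc(CO)cc(OC)c1OC | starting material
12 | (3,4,5-trimethoxyphenyl)methyl N,N-diisopropylcarbamate | COc1cc(COC(=O)N(C(C)C)C(C)C)cc(OC)c1OC | intermediate
13 | lithio(3,4,5-trimethoxyphenyl)methyl N,N-diisopropylcarbamate (racemic, TMEDA complex) | [Li]C(OC(=O)N(C(C)C)C(C)C)c1cc(OC)c(OC)c(OC)c1 | intermediate
14 | lithium 2-[(2R,3R)-4-(3,4-dimethoxyphenyl)-3-methylbutan-2-yl]-2-{[(diisopropylcarbamoyl)oxy](3,4,5-trimethoxyphenyl)methyl}-4,4,5,5-tetramethyl-1,3,2-dioxaborolan-2-uide (both epimers at the benzylic carbon) | COc1ccc(C[C@@H](C)[C@@H](C)[B-]2(OC(C)(C)C(C)(C)O2)C(OC(=O)N(C(C)C)C(C)C)c2cc(OC)c(OC)c(OC)c2)cc1OC.[Li+] | intermediate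
15 | 2-[(1RS,2S,3R)-4-(3,4-dimethoxyphenyl)-2,3-dimethyl-1-(3,4,5-trimethoxyphenyl)butyl]-4,4,5,5-tetramethyl-1,3,2-dioxaborolane (same spatial arrangement at the two methyl-bearing carbons as in 10) | COc1ccc(C[C@@H](C)[C@@H](C)C(B2OC(C)(C)C(C)(C)O2)c2cc(OC)c(OC)c(OC)c2)cc1OC | intermediate
16 | (1RS,2R,3R)-4-(3,4-dimethoxyphenyl)-2,3-dimethyl-1-(3,4,5-trimethoxyphenyl)butan-1-ol | COc1ccc(C[C@@H](C)[C@@H](C)C(O)c2cc(OC)c(OC)c(OC)c2)cc1OC | intermediate
17 | (2R,3R)-4-(3,4-dimethoxyphenyl)-2,3-dimethyl-1-(3,4,5-trimethoxyphenyl)butan-1-one | COc1ccc(C[C@@H](C)[C@@H](C)C(=O)c2cc(OC)c(OC)c(OC)c2)cc1OC | intermediate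
18 | (1R,2R,3R)-4-(3,4-dimethoxyphenyl)-2,3-dimethyl-1-(3,4,5-trimethoxyphenyl)butan-1-ol | COc1ccc(C[C@@H](C)[C@@H](C)[C@@H](O)c2cc(OC)c(OC)c(OC)c2)cc1OC | intermediate
19 | (2S,3S,4R,5R)-2-(3,4-dimethoxyphenyl)-3,4-dimethyl-5-(3,4,5-trimethoxyphenyl)oxolane | COc1ccc([C@H]2O[C@@H](c3cc(OC)c(OC)c(OC)c3)[C@H](C)[C@@H]2C)cc1OC | target

**Step count**

Total: 8 steps. Longest linear sequence: 6 steps (steps 1, 3, 5, 6, 7, 8).

**Steps most likely to fail**

1. Step 8 (DDQ ring closure). Hydride abstraction may not stay confined to the C2 methylene. The C5 carbinol can be oxidised back to the ketone, the product can be oxidised further at its doubly activated C2–H, and the C2 cation can be captured by ring C in a Friedel–Crafts closure.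
   Fallback, from 17 back to 19: oxidation and C–O bond formation are separated, so that complete oxidation at C2 becomes the aim. Ketone 17, whose C5 is already at the ketone level, is treated with DDQ (2.5 equiv) in CH2Cl2/H2O. This should give the 1,4-diketone (2S,3R)-1-(3,4-dimethoxyphenyl)-2,3-dimethyl-4-(3,4,5-trimethoxyphenyl)butane-1,4-dione F1. LiBH(s-Bu)3 in THF at −78 °C then reduces both carbonyl groups under Felkin–Anh control to the 1,4-diol (1S,2S,3R,4R)-1-(3,4-dimethoxyphenyl)-2,3-dimethyl-4-(3,4,5-trimethoxyphenyl)butane-1,4-diol F2. MsCl/Et3N in CH2Cl2 at 0 °C ionises a benzylic hydroxyl, preferentially the one at C2 next to the more electron-rich ring B, and the other hydroxyl closes ring A trans to the neighbouring methyl group to give 19. Both carbinol centres of F2 already have the configuration of the target, so either direction of ionisation should lead to 19.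

2. Step 3 (key step). Capture of the bulky sparteine-bound carbenoid by the hindered secondary boronic ester 8 may be slow in the second cycle, so that 6 decomposes before the boronate forms. Any shortfall in the enantioselectivity of the deprotonation is also carried into the product as the unlike diastereomer.
   Fallback, from 5 (with 3) back to 10: the carbenoid is released from a stored, enantiopure precursor instead of being made by asymmetric deprotonation at the time of use. Deprotonation of 5 with s-BuLi/(−)-sparteine in Et2O at −78 °C and quenching with Me3SnCl gives (S)-1-(trimethylstannyl)ethyl 2,4,6-triisopropylbenzoate F3, which is brought to enantiopurity by recrystallisation. Tin–lithium exchange with n-BuLi in Et2O at −78 °C releases diamine-free 6, which is smaller and should add faster to boron. Reaction with 3, warming, filtration, and a second portion of F3/n-BuLi with crude 8 lead to 10.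

3. Step 5 (third homologation). Ring lithiation of the trimethoxyarene can compete with benzylic lithiation. Boronate formation with the α,β-branched boronic ester 10 may be slow and reversible, so that the lithiated carbamate decomposes before it is trapped.
   Fallback, from 10 back to 15: the polarity of the C4–C5 construction is reversed by a Matteson homologation. (Dichloromethyl)lithium, made from CH2Cl2 and n-BuLi in THF at −100 °C, is added to 10 and the boronate is rearranged with ZnCl2 on warming. This should give the α-chloro boronic ester 2-[(1RS,2R,3R)-1-chloro-4-(3,4-dimethoxyphenyl)-2,3-dimethylbutyl]-4,4,5,5-tetramethyl-1,3,2-dioxaborolane F4. (3,4,5-Trimethoxyphenyl)magnesium bromide (from 5-bromo-1,2,3-trimethoxybenzene and Mg) in THF at −78 °C → rt adds to boron, and the aryl group displaces chloride by 1,2-shift to give 15, which is oxidised to 16 as in step 5.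

**Further compounds**

F1 | step 8 | (2S,3R)-1-(3,4-dimethoxyphenyl)-2,3-dimethyl-4-(3,4,5-trimethoxyphenyl)butane-1,4-dione | COc1ccc(C(=O)[C@@H](C)[C@@H](C)C(=O)c2cc(OC)c(OC)c(OC)c2)cc1OC
F2 | step 8 | (1S,2S,3R,4R)-1-(3,4-dimethoxyphenyl)-2,3-dimethyl-4-(3,4,5-trimethoxyphenyl)butane-1,4-diol | COc1ccc([C@@H](O)[C@@H](C)[C@@H](C)[C@@H](O)c2cc(OC)c(OC)c(OC)c2)cc1OC
F3 | step 3 | (S)-1-(trimethylstannyl)ethyl 2,4,6-triisopropylbenzoate | C[Sn](C)(C)[C@@H](C)OC(=O)c1c(C(C)C)cc(C(C)C)cc1C(C)C
F4 | step 5 | 2-[(1RS,2R,3R)-1-chloro-4-(3,4-dimethoxyphenyl)-2,3-dimethylbutyl]-4,4,5,5-tetramethyl-1,3,2-dioxaborolane | COc1ccc(C[C@@H](C)[C@@H](C)C(Cl)B2OC(C)(C)C(C)(C)O2)cc1OC
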